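**Target:** 4-[(3E,7E)-10-[(1S)-2,2-dimethyl-6-methylidenecyclohexyl]-4,8-dimethyldeca-3,7-dien-1-yl]furan-2(5H)-one. It has one stereocentre (S, the ring CH between C(=CH2) and CMe2) and two E-trisubstituted alkenes.

**Retrosynthetic overview**
1. 28 ⇒ Negishi C(sp3)–C(sp2) disconnection at the lactone C4–CH2 bond: alkyl iodide 25 + 4-bromofuran-2(5H)-one 26.
2. 25 ⇒ Negishi disconnection at the ring-side C(Me)–CH2 bond: (S)-iodide 13 + dienyl iodide 22. 22 comes from two pent-3-yn-1-ol (14) units, and both E-alkenes come from syn-hydrozirconation/iodination.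
3. 13 ⇒ keto ester 9: the two-carbon arm, the exocyclic methylene and the (S) centre all come from one catalytic enantioselective [3,3] shift of 2-alkoxyacrylate 8 (proposed new step).
4. 8 ⇒ allylic alcohol 5 ⇒ 3-methylcyclohex-2-en-1-one 1 (cuprate addition, enol triflate, carbonylation).
5. Ring order: no ring is closed in the route. The carbocycle is bought as 1 and carried from the start; the butenolide is bought as 26 and attached last.

**Assumption:** 1, 6, 14 and 26 are bought. The guanidinium catalyst of step 6 is made separately from trans-cyclohexane-1,2-diamine. The catalyst enantiomer is chosen to deliver the (S) product; the sense of induction is checked in the first run.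

**Route**

Step 1
Reactants: 1 3-methylcyclohex-2-en-1-one
Product: 3 3,3-dimethylcyclohex-1-en-1-yl trifluoromethanesulfonate, via lithium enolate 2 (not isolated)
Conditions: Me2CuLi (from CuI + 2 MeLi), Et2O, 0 °C; then PhNTf2, THF, 0 °C → rt
Reagents that add atoms: lithium dimethylcuprate, [Li+].C[Cu-]C; N-phenylbis(trifluoromethanesulfonimide), O=S(=O)(N(c1ccccc1)S(=O)(=O)C(F)(F)F)C(F)(F)F
Why: Cuprate conjugate addition gives the regiodefined enolate 2 (C3 becomes CMe2, so no stereocentre arises), and O-sulfonylation by PhNTf2 (McMurry–Scott enolate trapping) fixes the double bond next to the quaternary carbon.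

Step 2
Reactants: 3 3,3-dimethylcyclohex-1-en-1-yl trifluoromethanesulfonate
Product: 4 methyl 3,3-dimethylcyclohex-1-ene-1-carboxylate
Conditions: Pd(OAc)2 (3 mol%), PPh3 (6 mol%), CO (1 atm), MeOH, Et3N, DMF, 60 °C
Reagents that add atoms: carbon monoxide, [C-]#[O+]; methanol, CO
Why: Zerovalent palladium adds into the vinyl C–OTf bond, CO inserts and methanol cleaves the acylpalladium (palladium-catalysed alkoxycarbonylation of an enol triflate).

Step 3
Reactants: 4 methyl 3,3-dimethylcyclohex-1-ene-1-carboxylate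
Product: 5 (3,3-dimethylcyclohex-1-en-1-yl)methanol
Conditions: i-Bu2AlH (2.5 equiv), CH2Cl2, −78 → 0 °C; aq. KNaC4H4O6 work-up
Reagents that add atoms: none
Why: Two hydride transfers from i-Bu2AlH reduce the conjugated ester 1,2 to the allylic alcohol (ester reduction) without touching the trisubstituted alkene.

Step 4
Reactants: 5 (3,3-dimethylcyclohex-1-en-1-yl)methanol; 6 methyl 2-diazo-2-(dimethoxyphosphoryl)acetate
Product: 7 methyl 2-(dimethoxyphosphoryl)-2-[(3,3-dimethylcyclohex-1-en-1-yl)methoxy]acetate (racemic)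
Conditions: Rh2(OAc)4 (1 mol%), toluene, 80 °C, slow addition of 6
Reagents that add atoms: none
Why: The rhodium carbenoid from 6 inserts into the O–H bond (carbenoid O–H insertion) faster than it cyclopropanates the hindered trisubstituted alkene; the racemic α-carbon is destroyed in step 5.

Step 5
Reactants: 7 methyl 2-(dimethoxyphosphoryl)-2-[(3,3-dimethylcyclohex-1-en-1-yl)methoxy]acetate
Product: 8 methyl 2-[(3,3-dimethylcyclohex-1-en-1-yl)methoxy]prop-2-enoate
Conditions: 37% aq. HCHO, K2CO3, THF, rt
Reagents that add atoms: formaldehyde, C=O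
Why: Horner–Wadsworth–Emmons methylenation of the phosphonate with formaldehyde gives the 2-alkoxyacrylate, which is the vinyl half of the Claisen system.

Step 6
Reactants: 8 methyl 2-[(3,3-dimethylcyclohex-1-en-1-yl)methoxy]prop-2-enoate
Product: 9 methyl 3-[(1S)-2,2-dimethyl-6-methylidenecyclohexyl]-2-oxopropanoate
Conditions: N,N'-bis[trans-2-(2-phenyl-1H-pyrrol-1-yl)cyclohexyl]guanidinium tetrakis[3,5-bis(trifluoromethyl)phenyl]borate (20 mol%; one antipode, chosen for (S)-9), hexanes, 40 °C, 5–7 d
Reagents that add atoms: none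
Why: Proposed new method: a catalytic enantioselective Claisen rearrangement on a substrate class where it has not been shown (a 1-cycloalkenylmethyl 2-alkoxyacrylate whose allyl part carries a ring substituent on its central carbon and a quaternary carbon next to the bond-forming terminus): the guanidinium ion binds the ether oxygen and the ester carbonyl of 8 through two N–H···O hydrogen bonds, stabilises the enolate-like half of the polarised chair transition state and so lowers the barrier of the concerted [3,3] shift below that of the thermal background, while the 2-phenylpyrrole arms sit over the partly cationic cyclohexenyl half (cation–π contact) and leave only the Si face of the ring CH carbon open to the acrylate CH2 terminus, anti to the pseudoaxial methyl of the CMe2 unit, so that the C–C bond, the exocyclic methylene and the (S) centre arise in one event and the neopentylic position, which would resist an intermolecular SN2' attack, is reached inside a six-membered array; the closest known reaction type is the hydrogen-bond-donor- or chiral-Lewis-acid-catalysed Claisen (Gosteli–Claisen) rearrangement of acyclic 2-alkoxycarbonyl allyl vinyl ethers.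

Step 7
Reactants: 9 methyl 3-[(1S)-2,2-dimethyl-6-methylidenecyclohexyl]-2-oxopropanoate
Product: 11 2-[(1S)-2,2-dimethyl-6-methylidenecyclohexyl]acetic acid, via lithium keto carboxylate 10 (not isolated)
Conditions: LiOH, THF/H2O, 0 °C; then 30% H2O2, 0 °C → rt; then aq. HCl
Reagents that add atoms: hydrogen peroxide, OO
Why: Saponification gives the α-keto carboxylate 10, whose ketone adds hydroperoxide and fragments with loss of CO2 (oxidative decarboxylation of an α-keto acid); the stereocentre is β to the carbonyl and the unactivated alkene is inert to basic H2O2.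

Step 8
Reactants: 11 2-[(1S)-2,2-dimethyl-6-methylidenecyclohexyl]acetic acid
Product: 12 2-[(1S)-2,2-dimethyl-6-methylidenecyclohexyl]ethan-1-ol
Conditions: LiAlH4, THF, 0 °C → rt
Reagents that add atoms: none
Why: Hydride reduction of the carboxylic acid to the primary alcohol (LiAlH4 reduction) touches neither the alkene nor the stereocentre.

Step 9
Reactants: 12 2-[(1S)-2,2-dimethyl-6-methylidenecyclohexyl]ethan-1-ol
Product: 13 (2S)-2-(2-iodoethyl)-1,1-dimethyl-3-methylidenecyclohexane
Conditions: I2, PPh3, imidazole, CH2Cl2, 0 °C → rt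
Reagents that add atoms: iodine, II
Why: Appel-type iodination, in which iodide displaces the alkoxyphosphonium group at the unhindered primary carbon (SN2).

Step 10
Reactants: 14 pent-3-yn-1-ol
Product: 15 5-chloropent-2-yne
Conditions: SOCl2, pyridine, CH2Cl2, 0 °C → reflux
Reagents that add atoms: thionyl chloride, O=S(Cl)Cl
Why: Chlorosulfite formation followed by SN2 displacement by chloride (alcohol-to-chloride conversion with SOCl2/pyridine).

Step 11
Reactants: 15 5-chloropent-2-yne
Product: 17 (2E)-5-chloro-2-iodopent-2-ene, via alkenylzirconocene 16 (not isolated)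
Conditions: Cp2Zr(H)Cl (2 equiv; Cp = cyclopentadienyl), THF, 50 °C; then I2, 0 °C
Reagents that add atoms: iodine, II
Why: syn-Hydrozirconation (Schwartz) with excess Cp2Zr(H)Cl and warming equilibrates zirconium to the less hindered methyl-bearing carbon, and iodinolysis with retention gives the E-iodide, which fixes the alkene geometry.

Step 12
Reactants: 14 pent-3-yn-1-ol
Product: 18 5-iodopent-2-yne
Conditions: I2, PPh3, imidazole, CH2Cl2, 0 °C
Reagents that add atoms: iodine, II
Why: Appel-type iodination of a primary alcohol (SN2 on the alkoxyphosphonium ion).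

Step 13
Reactants: 18 5-iodopent-2-yne; 17 (2E)-5-chloro-2-iodopent-2-ene
Product: 20 (6E)-9-chloro-6-methylnon-6-en-2-yne, via pent-3-yn-1-ylzinc iodide 19 (not isolated)
Conditions: 18, Zn dust, LiCl, THF, 40 °C; then 17, Pd(PPh3)4 (3 mol%), THF, rt
Reagents that add atoms: none
Why: Zinc inserts into the primary C–I bond and the alkylzinc couples with the alkenyl iodide under zerovalent palladium with retention of the E geometry (Negishi coupling); the alkyl chloride and the alkyne are inert.

Step 14
Reactants: 20 (6E)-9-chloro-6-methylnon-6-en-2-yne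
Product: 22 (3E,7E)-1-chloro-8-iodo-4-methylnona-3,7-diene, via alkenylzirconocene 21 (not isolated)
Conditions: Cp2Zr(H)Cl (2 equiv), THF, 50 °C; then I2, 0 °C
Reagents that add atoms: iodine, II
Why: The same syn-hydrozirconation/iodinolysis as in step 11 (Schwartz hydrozirconation) sets the second E-alkene, since the alkyne reacts much faster than the trisubstituted alkene or the alkyl chloride.

Step 15
Reactants: 13 (2S)-2-(2-iodoethyl)-1,1-dimethyl-3-methylidenecyclohexane; 22 (3E,7E)-1-chloro-8-iodo-4-methylnona-3,7-diene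
Product: 24 (2S)-2-[(3E,7E)-10-chloro-3,7-dimethyldeca-3,7-dien-1-yl]-1,1-dimethyl-3-methylidenecyclohexane, via alkylzinc iodide 23 (not isolated)
Conditions: 13, Zn dust, LiCl, THF, 40 °C; then 22, PdCl2(dppf) (5 mol%; dppf = 1,1'-bis(diphenylphosphino)ferrocene), THF, rt
Reagents that add atoms: none
Why: Negishi C(sp3)–C(sp2) coupling, in which zerovalent palladium adds only into the alkenyl C–I bond of 22 and the bidentate dppf ligand suppresses β-hydride elimination, so ring and chain are joined with retention of alkene geometry and without touching the allylic stereocentre.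

Step 16
Reactants: 24 (2S)-2-[(3E,7E)-10-chloro-3,7-dimethyldeca-3,7-dien-1-yl]-1,1-dimethyl-3-methylidenecyclohexane
Product: 25 (2S)-2-[(3E,7E)-10-iodo-3,7-dimethyldeca-3,7-dien-1-yl]-1,1-dimethyl-3-methylidenecyclohexane
Conditions: NaI, acetone, reflux
Reagents that add atoms: sodium iodide, [Na+].[I-]
Why: Finkelstein halide exchange (SN2) at the primary carbon, driven by precipitation of NaCl.

Step 17
Reactants: 25 (2S)-2-[(3E,7E)-10-iodo-3,7-dimethyldeca-3,7-dien-1-yl]-1,1-dimethyl-3-methylidenecyclohexane; 26 4-bromofuran-2(5H)-one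
Product: 28 4-[(3E,7E)-10-[(1S)-2,2-dimethyl-6-methylidenecyclohexyl]-4,8-dimethyldeca-3,7-dien-1-yl]furan-2(5H)-one, via alkylzinc iodide 27 (not isolated)
Conditions: 25, Zn dust, LiCl, THF, 40 °C; then 26, Pd(PPh3)4 (5 mol%), THF, rt → 40 °C
Reagents that add atoms: none
Why: Negishi coupling of the alkylzinc with the vinylogous acyl bromide 26, whose C–Br bond adds readily to zerovalent palladium, while the organozinc neither deprotonates nor adds to the butenolide.

**Compound list**
1 | 3-methylcyclohex-2-en-1-one | CC1=CC(=O)CCC1 | starting material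
2 | lithium 3,3-dimethylcyclohex-1-en-1-olate | [Li+].[O-]C1=CC(C)(C)CCC1 | intermediate
3 | 3,3-dimethylcyclohex-1-en-1-yl trifluoromethanesulfonate | CC1(C)CCCC(OS(=O)(=O)C(F)(F)F)=C1 | intermediate
4 | methyl 3,3-dimethylcyclohex-1-ene-1-carboxylate | COC(=O)C1=CC(C)(C)CCC1 | intermediate
5 | (3,3-dimethylcyclohex-1-en-1-yl)methanol | OCC1=CC(C)(C)CCC1 | intermediate
6 | methyl 2-diazo-2-(dimethoxyphosphoryl)acetate | COC(=O)C(=[N+]=[N-])P(=O)(OC)OC | starting material
7 | methyl 2-(dimethoxyphosphoryl)-2-[(3,3-dimethylcyclohex-1-en-1-yl)methoxy]acetate (racemic) | COC(=O)C(OCC1=CC(C)(C)CCC1)P(=O)(OC)OC | intermediate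
8 | methyl 2-[(3,3-dimethylcyclohex-1-en-1-yl)methoxy]prop-2-enoate | C=C(OCC1=CC(C)(C)CCC1)C(=O)OC | intermediate
9 | methyl 3-[(1S)-2,2-dimethyl-6-methylidenecyclohexyl]-2-oxopropanoate | C=C1CCCC(C)(C)[C@@H]1CC(=O)C(=O)OC | intermediate
10 | lithium 3-[(1S)-2,2-dimethyl-6-methylidenecyclohexyl]-2-oxopropanoate | [Li+].C=C1CCCC(C)(C)[C@@H]1CC(=O)C(=O)[O-] | intermediate
11 | 2-[(1S)-2,2-dimethyl-6-methylidenecyclohexyl]acetic acid | C=C1CCCC(C)(C)[C@@H]1CC(=O)O | intermediate
12 | 2-[(1S)-2,2-dimethyl-6-methylidenecyclohexyl]ethan-1-ol | C=C1CCCC(C)(C)[C@@H]1CCO | intermediate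
13 | (2S)-2-(2-iodoethyl)-1,1-dimethyl-3-methylidenecyclohexane | C=C1CCCC(C)(C)[C@@H]1CCI | intermediate
14 | pent-3-yn-1-ol | CC#CCCO | starting material
15 | 5-chloropent-2-yne | CC#CCCCl | intermediate
16 | chlorobis(cyclopentadienyl)[(2E)-5-chloropent-2-en-2-yl]zirconium | Cl[Zr](/C(C)=C/CCCl)(C1C=CC=C1)C1C=CC=C1 | intermediate
17 | (2E)-5-chloro-2-iodopent-2-ene | I/C(C)=C/CCCl | intermediate
18 | 5-iodopent-2-yne | CC#CCCI | intermediate
19 | pent-3-yn-1-ylzinc iodide | CC#CCC[Zn]I | intermediate
20 | (6E)-9-chloro-6-methylnon-6-en-2-yne | CC#CCC/C(C)=C/CCCl | intermediate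
21 | chlorobis(cyclopentadienyl)[(2E,6E)-9-chloro-6-methylnona-2,6-dien-2-yl]zirconium | Cl[Zr](/C(C)=C/CC/C(C)=C/CCCl)(C1C=CC=C1)C1C=CC=C1 | intermediate
22 | (3E,7E)-1-chloro-8-iodo-4-methylnona-3,7-diene | I/C(C)=C/CC/C(C)=C/CCCl | intermediate
23 | {2-[(1S)-2,2-dimethyl-6-methylidenecyclohexyl]ethyl}zinc iodide | C=C1CCCC(C)(C)[C@@H]1CC[Zn]I | intermediate
24 | (2S)-2-[(3E,7E)-10-chloro-3,7-dimethyldeca-3,7-dien-1-yl]-1,1-dimethyl-3-methylidenecyclohexane | C=C1CCCC(C)(C)[C@@H]1CC/C(C)=C/CC/C(C)=C/CCCl | intermediate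
25 | (2S)-2-[(3E,7E)-10-iodo-3,7-dimethyldeca-3,7-dien-1-yl]-1,1-dimethyl-3-methylidenecyclohexane | C=C1CCCC(C)(C)[C@@H]1CC/C(C)=C/CC/C(C)=C/CCI | intermediate
26 | 4-bromofuran-2(5H)-one | BrC1=CC(=O)OC1 | starting material
27 | {(3E,7E)-10-[(1S)-2,2-dimethyl-6-methylidenecyclohexyl]-4,8-dimethyldeca-3,7-dien-1-yl}zinc iodide | C=C1CCCC(C)(C)[C@@H]1CC/C(C)=C/CC/C(C)=C/CCC[Zn]I | intermediate
28 | 4-[(3E,7E)-10-[(1S)-2,2-dimethyl-6-methylidenecyclohexyl]-4,8-dimethyldeca-3,7-dien-1-yl]furan-2(5H)-one | C=C1CCCC(C)(C)[C@@H]1CC/C(C)=C/CC/C(C)=C/CCC1=CC(=O)OC1 | target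

**Step count:** 17 steps in total. The longest linear sequence is 12 steps (steps 1–9, 15, 16, 17). The chain branch (steps 10–14) is 5 steps.

**Three steps most likely to fail**

Step 6 (the proposed new step). The bond-forming ring carbon is neopentylic and the allyl part is substituted on its central carbon. The catalysed rate may therefore be low, the racemic thermal pathway may compete, and the facial selectivity is untested; the ee is read at alcohol 12 by chiral GC. The fallback uses known chemistry, sets out from 5 and comes back at 11. Alcohol 5 is heated with MeC(OEt)3 and catalytic EtCO2H at 140 °C (Johnson–Claisen rearrangement) to give racemic ethyl 2-(2,2-dimethyl-6-methylidenecyclohexyl)acetate F1. Saponification with LiOH gives racemic 2-(2,2-dimethyl-6-methylidenecyclohexyl)acetic acid F2. The acid is resolved by fractional crystallisation of 1-phenylethan-1-aminium 2-[(1S)-2,2-dimethyl-6-methylidenecyclohexyl]acetate F3 (the amine enantiomer is chosen so that the salt of the (S)-acid is the less soluble one), and aq. HCl releases 11.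

Step 14. Regiocontrol of Zr–H addition rests on thermodynamic equilibration between a methyl and a primary alkyl substituent, so a few percent of the 3-iodo isomer is possible. Unlike in step 11, that isomer cannot be distilled off here, and slow attack on the trisubstituted alkene is also possible. The fallback sets out from 13 and comes back at 25, replacing steps 10–16; each E-alkene is built by Negishi carboalumination of a terminal alkyne.
- Iodide 13 is alkylated with LiC≡CH·H2NCH2CH2NH2 in DMSO to give (2S)-2-(but-3-yn-1-yl)-1,1-dimethyl-3-methylidenecyclohexane F4.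
- Me3Al with catalytic Cp2ZrCl2 in CH2Cl2 gives dimethyl{(1E)-4-[(1S)-2,2-dimethyl-6-methylidenecyclohexyl]-2-methylbut-1-en-1-yl}alumane F5, and I2 converts it into (2S)-2-[(3E)-4-iodo-3-methylbut-3-en-1-yl]-1,1-dimethyl-3-methylidenecyclohexane F6.
- Zinc insertion into commercial 4-iodo-1-(trimethylsilyl)but-1-yne gives [4-(trimethylsilyl)but-3-yn-1-yl]zinc iodide F7, which couples with F6 under Pd(PPh3)4 to give {(5E)-8-[(1S)-2,2-dimethyl-6-methylidenecyclohexyl]-6-methyloct-5-en-1-yn-1-yl}trimethylsilane F8.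
- K2CO3 in MeOH gives (2S)-1,1-dimethyl-3-methylidene-2-[(3E)-3-methyloct-3-en-7-yn-1-yl]cyclohexane F9.
- A second carboalumination gives dimethyl{(1E,5E)-8-[(1S)-2,2-dimethyl-6-methylidenecyclohexyl]-2,6-dimethylocta-1,5-dien-1-yl}alumane F10; its ate complex with n-BuLi opens oxirane to give (3E,7E)-10-[(1S)-2,2-dimethyl-6-methylidenecyclohexyl]-4,8-dimethyldeca-3,7-dien-1-ol F11.
- I2, PPh3 and imidazole then give 25.

Step 17. Zinc insertion on a small scale of late-stage material, followed by coupling to a base-sensitive and reducible bromobutenolide, risks protodezincation or reduction of 26. The fallback sets out from 25 and comes back at 28; it builds the lactone ring instead of coupling it. Iodide 25 is treated with t-BuLi (2.1 equiv, Et2O, −78 °C) to give {(3E,7E)-10-[(1S)-2,2-dimethyl-6-methylidenecyclohexyl]-4,8-dimethyldeca-3,7-dien-1-yl}lithium F12. This is acylated with 2-[(tert-butyldimethylsilyl)oxy]-N-methoxy-N-methylacetamide to give (5E,9E)-1-[(tert-butyldimethylsilyl)oxy]-12-[(1S)-2,2-dimethyl-6-methylidenecyclohexyl]-6,10-dimethyldodeca-5,9-dien-2-one F13. HF·pyridine gives (5E,9E)-12-[(1S)-2,2-dimethyl-6-methylidenecyclohexyl]-1-hydroxy-6,10-dimethyldodeca-5,9-dien-2-one F14. Ph3P=C=C=O in toluene at 110 °C acylates the hydroxyl group and closes the butenolide by intramolecular Wittig olefination to give 28.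

**Further compounds**
F1 | step 6 | ethyl 2-(2,2-dimethyl-6-methylidenecyclohexyl)acetate (racemic) | C=C1CCCC(C)(C)C1CC(=O)OCC
F2 | step 6 | 2-(2,2-dimethyl-6-methylidenecyclohexyl)acetic acid (racemic) | C=C1CCCC(C)(C)C1CC(=O)O
F3 | step 6 | 1-phenylethan-1-aminium 2-[(1S)-2,2-dimethyl-6-methylidenecyclohexyl]acetate (one amine enantiomer, its stereochemistry not shown) | C=C1CCCC(C)(C)[C@@H]1CC(=O)[O-].CC([NH3+])c1ccccc1
F4 | step 14 | (2S)-2-(but-3-yn-1-yl)-1,1-dimethyl-3-methylidenecyclohexane | C=C1CCCC(C)(C)[C@@H]1CCC#C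
F5 | step 14 | dimethyl{(1E)-4-[(1S)-2,2-dimethyl-6-methylidenecyclohexyl]-2-methylbut-1-en-1-yl}alumane | C=C1CCCC(C)(C)[C@@H]1CC/C(C)=C/[Al](C)C
F6 | step 14 | (2S)-2-[(3E)-4-iodo-3-methylbut-3-en-1-yl]-1,1-dimethyl-3-methylidenecyclohexane | C=C1CCCC(C)(C)[C@@H]1CC/C(C)=C/I
F7 | step 14 | [4-(trimethylsilyl)but-3-yn-1-yl]zinc iodide | C[Si](C)(C)C#CCC[Zn]I
F8 | step 14 | {(5E)-8-[(1S)-2,2-dimethyl-6-methylidenecyclohexyl]-6-methyloct-5-en-1-yn-1-yl}trimethylsilane | C=C1CCCC(C)(C)[C@@H]1CC/C(C)=C/CCC#C[Si](C)(C)C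
F9 | step 14 | (2S)-1,1-dimethyl-3-methylidene-2-[(3E)-3-methyloct-3-en-7-yn-1-yl]cyclohexane | C=C1CCCC(C)(C)[C@@H]1CC/C(C)=C/CCC#C
F10 | step 14 | dimethyl{(1E,5E)-8-[(1S)-2,2-dimethyl-6-methylidenecyclohexyl]-2,6-dimethylocta-1,5-dien-1-yl}alumane | C=C1CCCC(C)(C)[C@@H]1CC/C(C)=C/CC/C(C)=C/[Al](C)C
F11 | step 14 | (3E,7E)-10-[(1S)-2,2-dimethyl-6-methylidenecyclohexyl]-4,8-dimethyldeca-3,7-dien-1-ol | C=C1CCCC(C)(C)[C@@H]1CC/C(C)=C/CC/C(C)=C/CCO
F12 | step 17 | {(3E,7E)-10-[(1S)-2,2-dimethyl-6-methylidenecyclohexyl]-4,8-dimethyldeca-3,7-dien-1-yl}lithium | C=C1CCCC(C)(C)[C@@H]1CC/C(C)=C/CC/C(C)=C/CC[Li]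
F13 | step 17 | (5E,9E)-1-[(tert-butyldimethylsilyl)oxy]-12-[(1S)-2,2-dimethyl-6-methylidenecyclohexyl]-6,10-dimethyldodeca-5,9-dien-2-one | C=C1CCCC(C)(C)[C@@H]1CC/C(C)=C/CC/C(C)=C/CCC(=O)CO[Si](C)(C)C(C)(C)C
F14 | step 17 | (5E,9E)-12-[(1S)-2,2-dimethyl-6-methylidenecyclohexyl]-1-hydroxy-6,10-dimethyldodeca-5,9-dien-2-one | C=C1CCCC(C)(C)[C@@H]1CC/C(C)=C/CC/C(C)=C/CCC(=O)CO
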